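## Analysis of the target

Locants used throughout are labdane-type: ring A is C1–C5 and C10, ring B is C5–C10, C11–C16 is the side chain on C9, C17 is the formyl carbon on C8, C18/C19 are the methyls on C4 and C20 is the methyl on C10. Systematic names of the bicyclic compounds use naphthalene locants.

The target 30 is a trans-fused decalin (ent-labdane series) in which ring B (C5–C6=C7–C8–C9–C10) is a cyclohexene and ring A carries the C4 gem-dimethyl group and the angular C10 methyl. The four stereocentres C5, C8, C9 and C10 are exactly the four sp3 carbons of that cyclohexene. H-5 is trans to the C10 methyl, the C9 chain is cis to the C10 methyl (equatorial) and the C8 formyl group is trans to the C9 chain (equatorial), so H-5 and H-8 lie on opposite faces of ring B. C9 carries a two-carbon link to a trisubstituted (E)-alkene C13=C14 with CH2OAc trans to CO2H; this geometry must be built deliberately, since the Z isomer would lactonise. The sensitive unit is the β,γ-unsaturated aldehyde: H-8 is both allylic and α to the formyl group, so acid or base epimerises C8 or moves C6=C7 into conjugation, and C8 cannot be corrected by equilibration once alkene and aldehyde coexist. The allylic acetate and the free acid restrict the end game to mild acidic or neutral conditions. The hard points are the congested C5–C10 bond (quaternary C10 joined to a carbon flanked by quaternary C4) and the 5,8-trans relationship, which a suprafacial [4+2] addition of a reactive (E,E)-diene cannot deliver. The feature that invites the key move is that ring B is a Diels–Alder retron (C6=C7 with C5–C10 and C8–C9 as σ-bonds) and that C5 and C10 are already linked through C1–C4, so the cycloaddition can be intramolecular and close rings A and B together.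

## Retrosynthetic reasoning

**30 ⇒ 29.** The C17 aldehyde is made last, by neutral oxidation of the primary alcohol of hydroxy acid 29, so that the labile β,γ-unsaturated aldehyde never meets acid, base or a metal reagent. Alcohol and acid are unveiled together from the silyl ether and tert-butyl ester of 28.

**28 ⇒ 23 + 26.** The C12–C13 bond (sp3–sp2) is cut. Forward, hydroboration of the C9 vinyl group of 23 and B-alkyl Suzuki coupling with the (Z)-enol triflate 26 transfer the alkene geometry with retention. The geometry is therefore set earlier, by chelation-controlled triflation of β-keto ester 25, itself from chloride 24. Cutting here keeps the whole polar side chain out of the core synthesis.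

**23 ⇒ 20 ⇒ 19.** The C8–H bond and the position of the ring alkene are traced to a reductive 1,3-transposition of the tosylhydrazone 20 of the Δ7-6-ketone 19. Hydride enters C6 from the face opposite the axial C10 and C4 methyls, the resulting diazene 22 sits on the methyl face, and its hydrogen is handed suprafacially to C8 while the alkene moves to C6=C7. This sets H-8 cis to the C10 methyl without ever making C8 acidic in the presence of the C6=C7 alkene.

**19 ⇒ 18 ⇒ 17.** Enone 19 comes from the silyl enol ether 18 by Saegusa oxidation, which places the enone regiospecifically and erases C8. The vinyl group of 18 comes from the C9 aldehyde of 17 by methylenation.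

**17 ⇒ 16 (key).** The C5–C10 and C8–C9 bonds are cut: an intramolecular Diels–Alder reaction of the acyclic, achiral trienal 16. This is the only [4+2] partition that puts the alkene at C6=C7. It cannot set C8 correctly, because the 5,8-trans relationship would need a (Z)-diene terminus. The diene therefore carries a silyloxy group at C6, which matches the polarity of the enal (C5 nucleophilic, C10 electrophilic) and provides the handle for the C8 correction above. The step forms both rings and C5, C9 and C10 from a precursor with no ring and no stereocentre.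

**16 ⇒ 15 ⇒ 14 ⇒ 10 + 12.** The enal comes from ester 14 by reduction to 15 and allylic oxidation, after the dienol ether is in place, since an enal would not survive enolisation conditions. The C1–C10 bond is cut: hydroboration of the terminal alkene of 10 and B-alkyl Suzuki coupling with (E)-enol triflate 12 (from acetoacetate 11) fix the (E)-geometry of C9=C10, which later fixes C9 relative to C10.

**10 ⇒ 8 ⇒ 6 ⇒ 3 + 4; 3 ⇒ 1 + 2.** The 2-silyloxydiene 10 is the kinetic α′-silyl enol ether of enone 8. Enone 8 is the aldol condensation product (via 6) of methyl ketone 3 with aldehyde 4, which brings in C8 and C17. Ketone 3, with the C4 quaternary carbon and C1–C3, is the conjugate allylation product of mesityl oxide 1 and allylsilane 2.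

## Alternatives that were turned down

**Alternative 1:** the textbook route, cutting C4–C5 and C9–C10. Forward key step: enantioselective proton-initiated polyene bicyclisation of homofarnesyl acetate A1 to the bicyclic Δ7-alkene A2, then allylic oxidation at C17 and at C6 to reach an enone of the type of 19, and the same transposition. Turned down because the cyclisation ends in a C8 cation that eliminates to mixtures of alkene isomers. Without an aryl terminator the enantioselectivity of proton-initiated cyclisations is modest. C17 arrives as an unfunctionalised methyl, so two separate, regiochemically ambiguous allylic oxidations are needed. The key step solves only the part (trans-decalin, C9) that is easy and leaves C8, C17 and the alkene position open.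

**Alternative 2:** cutting C8–C9 by an Ireland–Claisen ring contraction of the trans-fused δ-lactone A3 to the cyclohexene acid A4. This forms ring B with C6=C7 in place. Turned down on mechanism: the six-membered lactone enforces a boat transition state, in which an (E)-alkenyl group gives the C8 and C9 substituents cis (A4 is the 8-epimer). The (Z)-alkene that would give trans must eclipse its CH2OSi group with the quaternary C10. Epimerising C9 afterwards is thermodynamically weak (equatorial carbonyl next to the quaternary C10). In addition A3 already needs three stereocentres (C5, C6, C10), so the precursor is not much simpler than the product.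

**Alternative 3:** dearomatisation, cutting C1–C10. Forward key step: intramolecular para-alkylation of phenol A5 to the cross-conjugated dienone A6, which makes ring A and the C10 quaternary centre from a flat arene. Turned down because a simple SN2 alkylative dearomatisation has no reliable enantioselective version, so A6 would be racemic. The later cuprate addition at C9 would go anti to the C10 methyl and give the axial, wrong C9 epimer. C8, C9 and C17 would all have to be added afterwards, which costs more steps than the dearomatisation saves.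

Key step: step 9

Assumption: compounds 1, 2, 4, 11 and 24 are taken as commercial; the (S)-oxazaborolidinium catalyst in step 9 is assumed to shield the enal face that leads to 17 as drawn, and if the sense is found to be opposite the (R)-catalyst is used without other change.

## Route

Step 1
Reactants: 1 mesityl oxide (4-methylpent-3-en-2-one); 2 allyltrimethylsilane
Product: 3 4,4-dimethylhept-6-en-2-one
Conditions: TiCl4, CH2Cl2, −78 °C; H2O
Reagents that add atoms: none
Why: Hosomi–Sakurai conjugate allylation: the TiCl4-activated enone is attacked by the allylsilane at the β,β-disubstituted carbon, giving the quaternary C4 with C1–C3 attached; no stereocentre is formed.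

Step 2
Reactants: 3 4,4-dimethylhept-6-en-2-one; 4 [(tert-butyldimethylsilyl)oxy]acetaldehyde
Product: 6 1-[(tert-butyldimethylsilyl)oxy]-2-hydroxy-6,6-dimethylnon-8-en-4-one (racemic), via lithium enolate 5 (not isolated)
Conditions: LDA, THF, −78 °C; then 4; aq. NH4Cl
Reagents that add atoms: none
Why: Kinetic deprotonation takes the methyl protons rather than the neopentyl CH2, and the enolate adds to the aldehyde (aldol addition); the carbinol centre is racemic and is removed in step 3.

Step 3
Reactants: 6 1-[(tert-butyldimethylsilyl)oxy]-2-hydroxy-6,6-dimethylnon-8-en-4-one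
Product: 8 (2E)-1-[(tert-butyldimethylsilyl)oxy]-6,6-dimethylnona-2,8-dien-4-one, via mesylate 7 (not isolated)
Conditions: MsCl, Et3N, CH2Cl2, 0 °C → rt
Reagents that add atoms: none
Why: Mesylation and E1cB elimination of the aldol should give the conjugated enone, the (E)-alkene being the thermodynamic product.

Step 4
Reactants: 8 (2E)-1-[(tert-butyldimethylsilyl)oxy]-6,6-dimethylnona-2,8-dien-4-one
Product: 10 (2E,4Z)-1,4-bis[(tert-butyldimethylsilyl)oxy]-6,6-dimethylnona-2,4,8-triene, via lithium dienolate 9 (not isolated)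
Conditions: LDA, THF, −78 °C; TBSCl, HMPA, −78 → 0 °C
Reagents that add atoms: tert-butyldimethylsilyl chloride, CC(C)(C)[Si](C)(C)Cl
Why: Kinetic α′-deprotonation of the enone (cross-conjugated dienolate, as with isophorone) and O-silylation give the 2-silyloxy-1,3-diene; the bulky tert-alkyl group sits cis to oxygen (Z), away from the vinyl group, and so lies "outside" on the diene.

Step 5
Reactants: 11 ethyl acetoacetate
Product: 12 ethyl (2E)-3-{[(trifluoromethyl)sulfonyl]oxy}but-2-enoate
Conditions: Tf2O, aq. Me4NOH, hexanes, 5 °C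
Reagents that add atoms: trifluoromethanesulfonic anhydride, O=S(=O)(OS(=O)(=O)C(F)(F)F)C(F)(F)F
Why: O-Triflation of the enolate with a non-coordinating ammonium counter-ion should give the non-chelated (E)-enol triflate, triflate trans to the ester.

Step 6
Reactants: 10 (2E,4Z)-1,4-bis[(tert-butyldimethylsilyl)oxy]-6,6-dimethylnona-2,4,8-triene; 12 ethyl (2E)-3-{[(trifluoromethyl)sulfonyl]oxy}but-2-enoate
Product: 14 ethyl (2E,8Z,10E)-9,12-bis[(tert-butyldimethylsilyl)oxy]-3,7,7-trimethyldodeca-2,8,10-trienoate, via alkylborane 13 (not isolated)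
Conditions: 9-BBN, THF, rt; then 12, Pd(dppf)Cl2 (5 mol %), AsPh3, K3PO4, DMF/H2O, rt
Reagents that add atoms: none
Why: 9-BBN hydroborates only the monosubstituted terminal alkene (anti-Markovnikov), and the B-alkyl Suzuki–Miyaura coupling proceeds with retention at the sp2 carbon, so the (E)-geometry of C9=C10 comes from 12.

Step 7
Reactants: 14 ethyl (2E,8Z,10E)-9,12-bis[(tert-butyldimethylsilyl)oxy]-3,7,7-trimethyldodeca-2,8,10-trienoate
Product: 15 (2E,8Z,10E)-9,12-bis[(tert-butyldimethylsilyl)oxy]-3,7,7-trimethyldodeca-2,8,10-trien-1-ol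
Conditions: DIBAL-H, CH2Cl2, −78 °C; Rochelle salt
Reagents that add atoms: none
Why: 1,2-Reduction of the conjugated ester to the allylic alcohol; the silyl ether and the silyl enol ether are inert to DIBAL-H at −78 °C.

Step 8
Reactants: 15 (2E,8Z,10E)-9,12-bis[(tert-butyldimethylsilyl)oxy]-3,7,7-trimethyldodeca-2,8,10-trien-1-ol
Product: 16 (2E,8Z,10E)-9,12-bis[(tert-butyldimethylsilyl)oxy]-3,7,7-trimethyldodeca-2,8,10-trienal
Conditions: MnO2, CH2Cl2, rt
Reagents that add atoms: none
Why: Selective neutral oxidation of the allylic alcohol to the enal; the acid-labile dienol ether is not touched.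

Step 9
Reactants: 16 (2E,8Z,10E)-9,12-bis[(tert-butyldimethylsilyl)oxy]-3,7,7-trimethyldodeca-2,8,10-trienal
Product: 17 (1R,2R,4aR,8aR)-4-[(tert-butyldimethylsilyl)oxy]-2-{[(tert-butyldimethylsilyl)oxy]methyl}-5,5,8a-trimethyl-1,2,4a,5,6,7,8,8a-octahydronaphthalene-1-carbaldehyde
Conditions: (S)-o-tolyl-CBS oxazaborolidine (20 mol %), Tf2NH (18 mol %), CH2Cl2, −78 → −40 °C
Reagents that add atoms: none
Why: Proposed new method: a cationic chiral oxazaborolidinium ion binds the formyl group of 16 and the tethered 2-silyloxydiene adds across C9=C10 in a concerted but asynchronous [4+2] process (C5–C10 bond leading, Mukaiyama–Michael-like); the closest known reaction types are oxazaborolidinium-catalysed Diels–Alder reactions of enals with 2-silyloxydienes and the same catalysts in intramolecular Diels–Alder reactions of trienals, neither yet shown for a β,β-disubstituted enal that creates an angular quaternary carbon. Ring B (C5–C6=C7–C8–C9–C10) is the six-membered cycloadduct ring, and ring A (C1–C5, C10) is closed by the C5–C10 bond through the four-atom tether C1–C4 (type 1 intramolecular Diels–Alder of a 1,3,9-decatriene, the C5–C10 bond forming 6-exo with respect to the enal). Regiochemistry is fixed by the tether and is electronically matched, since the silyloxy group at C6 makes C5 the nucleophilic diene terminus and the coordinated enal makes C10 the electrophilic carbon. C10 is set by the catalyst, which shields one face of the s-trans enal, and C9 follows from C10 because addition is suprafacial on the (E)-alkene, so CHO and the C10 methyl end up cis. C5 is set by the endo transition state (coordinated formyl group under the diene, tether exo), which gives the trans ring fusion, and the C10 methyl reinforces this by destabilising the cis-fused arrangement. C8 is set by the (E)-geometry of the C7=C8 terminus (CH2OTBS cis to CHO); this is the wrong relative configuration for the target and is deliberately erased in step 11 and reset in step 13. The selectivities needed are endo over exo and one enal face over the other; the gem-dimethyl group at C4 helps by pre-folding the tether.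

Step 10
Reactants: 17 (1R,2R,4aR,8aR)-4-[(tert-butyldimethylsilyl)oxy]-2-{[(tert-butyldimethylsilyl)oxy]methyl}-5,5,8a-trimethyl-1,2,4a,5,6,7,8,8a-octahydronaphthalene-1-carbaldehyde
Product: 18 tert-butyl({(1R,2S,4aR,8aS)-4-[(tert-butyldimethylsilyl)oxy]-1-ethenyl-5,5,8a-trimethyl-1,2,4a,5,6,7,8,8a-octahydronaphthalen-2-yl}methoxy)dimethylsilane
Conditions: Ph3PCH3Br, KHMDS, THF, −78 → 0 °C
Reagents that add atoms: methyltriphenylphosphonium bromide, C[P+](c1ccccc1)(c1ccccc1)c1ccccc1.[Br-]
Why: Wittig methylenation with the small non-stabilised ylide converts C11 into the vinyl group C11=C12; low temperature limits epimerisation at C9 and the silyl enol ether is inert to the ylide.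

Step 11
Reactants: 18 tert-butyl({(1R,2S,4aR,8aS)-4-[(tert-butyldimethylsilyl)oxy]-1-ethenyl-5,5,8a-trimethyl-1,2,4a,5,6,7,8,8a-octahydronaphthalen-2-yl}methoxy)dimethylsilane
Product: 19 (4S,4aS,8aR)-3-{[(tert-butyldimethylsilyl)oxy]methyl}-4-ethenyl-4a,8,8-trimethyl-4a,5,6,7,8,8a-hexahydronaphthalen-1(4H)-one
Conditions: Pd(OAc)2 (1.1 equiv), MeCN, rt
Reagents that add atoms: none
Why: Saegusa–Ito oxidation: the silyl enol ether gives a palladium enolate at C7 and syn β-hydride elimination of H-8 gives the Δ7-6-ketone regiospecifically, which removes the wrong C8 centre.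

Step 12
Reactants: 19 (4S,4aS,8aR)-3-{[(tert-butyldimethylsilyl)oxy]methyl}-4-ethenyl-4a,8,8-trimethyl-4a,5,6,7,8,8a-hexahydronaphthalen-1(4H)-one
Product: 20 N'-[(4S,4aS,8aR)-3-{[(tert-butyldimethylsilyl)oxy]methyl}-4-ethenyl-4a,8,8-trimethyl-4a,5,6,7,8,8a-hexahydronaphthalen-1(4H)-ylidene]-4-methylbenzenesulfonohydrazide
Conditions: TsNHNH2, EtOH, 70 °C
Reagents that add atoms: 4-methylbenzenesulfonohydrazide, Cc1ccc(cc1)S(=O)(=O)NN
Why: Condensation to the α,β-unsaturated tosylhydrazone; cyclisation to a pyrazoline is blocked because the β-carbon C8 is fully substituted.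

Step 13
Reactants: 20 N'-[(4S,4aS,8aR)-3-{[(tert-butyldimethylsilyl)oxy]methyl}-4-ethenyl-4a,8,8-trimethyl-4a,5,6,7,8,8a-hexahydronaphthalen-1(4H)-ylidene]-4-methylbenzenesulfonohydrazide
Product: 23 tert-butyl{[(1R,2S,4aR,8aS)-1-ethenyl-5,5,8a-trimethyl-1,2,4a,5,6,7,8,8a-octahydronaphthalen-2-yl]methoxy}dimethylsilane, via allylic tosylhydrazine 21 (not isolated), via allylic diazene 22 (not isolated)
Conditions: catecholborane, CHCl3, 0 °C; then NaOAc·3H2O, reflux
Reagents that add atoms: none
Why: Reductive 1,3-transposition of an enone tosylhydrazone (Kabalka alkene-migration reduction): hydride adds to C6 from the face opposite the axial C10 and C4 methyls, so the diazene formed after loss of sulfinate sits axial on the methyl face. It transfers its hydrogen suprafacially to C8 with loss of N2 (retro-ene), which sets H-8 cis to the C10 methyl (CH2OTBS equatorial, trans to the vinyl group) and places the alkene at C6=C7.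

Step 14
Reactants: 24 tert-butyl 4-chloro-3-oxobutanoate
Product: 25 tert-butyl 4-acetoxy-3-oxobutanoate
Conditions: KOAc, DMF, rt
Reagents that add atoms: potassium acetate, CC(=O)[O-].[K+]
Why: SN2 displacement of the activated α′-chloride of the β-keto ester by acetate.

Step 15
Reactants: 25 tert-butyl 4-acetoxy-3-oxobutanoate
Product: 26 tert-butyl (2Z)-4-acetoxy-3-{[(trifluoromethyl)sulfonyl]oxy}but-2-enoate
Conditions: LiOTf, i-Pr2NEt, Tf2O, CH2Cl2, −78 → 0 °C
Reagents that add atoms: trifluoromethanesulfonic anhydride, O=S(=O)(OS(=O)(=O)C(F)(F)F)C(F)(F)F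
Why: O-Triflation of the lithium-chelated enolate should give the (Z)-enol triflate (triflate cis to the ester), which places CH2OAc trans to the ester as in the target.

Step 16
Reactants: 23 tert-butyl{[(1R,2S,4aR,8aS)-1-ethenyl-5,5,8a-trimethyl-1,2,4a,5,6,7,8,8a-octahydronaphthalen-2-yl]methoxy}dimethylsilane; 26 tert-butyl (2Z)-4-acetoxy-3-{[(trifluoromethyl)sulfonyl]oxy}but-2-enoate
Product: 28 tert-butyl (2E)-4-acetoxy-3-{2-[(1R,2S,4aR,8aS)-2-{[(tert-butyldimethylsilyl)oxy]methyl}-5,5,8a-trimethyl-1,2,4a,5,6,7,8,8a-octahydronaphthalen-1-yl]ethyl}but-2-enoate, via alkylborane 27 (not isolated)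
Conditions: 9-BBN, THF, 50 °C; then 26, Pd(dppf)Cl2 (5 mol %), AsPh3, K3PO4, DMF/H2O, rt
Reagents that add atoms: none
Why: 9-BBN adds only to the monosubstituted vinyl group (the hindered cis-disubstituted ring alkene is inert), and the B-alkyl Suzuki–Miyaura coupling forms C12–C13 with retention of the triflate geometry, giving the (E)-alkene of the target.

Step 17
Reactants: 28 tert-butyl (2E)-4-acetoxy-3-{2-[(1R,2S,4aR,8aS)-2-{[(tert-butyldimethylsilyl)oxy]methyl}-5,5,8a-trimethyl-1,2,4a,5,6,7,8,8a-octahydronaphthalen-1-yl]ethyl}but-2-enoate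
Product: 29 (2E)-4-acetoxy-3-{2-[(1R,2S,4aR,8aS)-2-(hydroxymethyl)-5,5,8a-trimethyl-1,2,4a,5,6,7,8,8a-octahydronaphthalen-1-yl]ethyl}but-2-enoic acid
Conditions: TFA/CH2Cl2/H2O (10:10:1), 0 °C → rt; then NaHCO3, MeOH, 10 min; acidify to pH 4
Reagents that add atoms: none
Why: Acidolysis cleaves the tert-butyl ester (loss of isobutene) and the primary silyl ether in one operation; the acetate, the enoate and both alkenes should survive, and any trifluoroacetate of the alcohol is removed by the brief bicarbonate/methanol treatment.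

Step 18
Reactants: 29 (2E)-4-acetoxy-3-{2-[(1R,2S,4aR,8aS)-2-(hydroxymethyl)-5,5,8a-trimethyl-1,2,4a,5,6,7,8,8a-octahydronaphthalen-1-yl]ethyl}but-2-enoic acid
Product: 30 (2E)-4-acetoxy-3-{2-[(1R,2S,4aR,8aS)-2-formyl-5,5,8a-trimethyl-1,2,4a,5,6,7,8,8a-octahydronaphthalen-1-yl]ethyl}but-2-enoic acid (CNP0217581.1)
Conditions: Dess–Martin periodinane, NaHCO3, CH2Cl2, 0 °C; rapid filtration through buffered silica
Reagents that add atoms: none
Why: Dess–Martin oxidation of the primary alcohol under buffered, near-neutral conditions should give the aldehyde without epimerising C8 or moving the C6=C7 alkene; the free acid is tolerated.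

## Compound list

1 | mesityl oxide (4-methylpent-3-en-2-one) | CC(=O)C=C(C)C | starting material
2 | allyltrimethylsilane | C=CC[Si](C)(C)C | starting material
3 | 4,4-dimethylhept-6-en-2-one | CC(=O)CC(C)(C)CC=C | intermediate
4 | [(tert-butyldimethylsilyl)oxy]acetaldehyde | O=CCO[Si](C)(C)C(C)(C)C | starting material
5 | lithium 4,4-dimethylhepta-1,6-dien-2-olate (lithium enolate of 3) | [Li]OC(=C)CC(C)(C)CC=C | intermediate (not isolated)
6 | 1-[(tert-butyldimethylsilyl)oxy]-2-hydroxy-6,6-dimethylnon-8-en-4-one (racemic) | C=CCC(C)(C)CC(=O)CC(O)CO[Si](C)(C)C(C)(C)C | intermediate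
7 | 1-[(tert-butyldimethylsilyl)oxy]-6,6-dimethyl-4-oxonon-8-en-2-yl methanesulfonate (mesylate of 6) | C=CCC(C)(C)CC(=O)CC(OS(C)(=O)=O)CO[Si](C)(C)C(C)(C)C | intermediate (not isolated)
8 | (2E)-1-[(tert-butyldimethylsilyl)oxy]-6,6-dimethylnona-2,8-dien-4-one | C=CCC(C)(C)CC(=O)/C=C/CO[Si](C)(C)C(C)(C)C | intermediate
9 | lithium (2E,4Z)-1-[(tert-butyldimethylsilyl)oxy]-6,6-dimethylnona-2,4,8-trien-4-olate (lithium dienolate of 8) | C=CCC(C)(C)/C=C(O[Li])/C=C/CO[Si](C)(C)C(C)(C)C | intermediate (not isolated)
10 | (2E,4Z)-1,4-bis[(tert-butyldimethylsilyl)oxy]-6,6-dimethylnona-2,4,8-triene | C=CCC(C)(C)/C=C(O[Si](C)(C)C(C)(C)C)/C=C/CO[Si](C)(C)C(C)(C)C | intermediate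
11 | ethyl acetoacetate | CCOC(=O)CC(C)=O | starting material
12 | ethyl (2E)-3-{[(trifluoromethyl)sulfonyl]oxy}but-2-enoate | CCOC(=O)/C=C(\C)OS(=O)(=O)C(F)(F)F | intermediate
13 | B-alkyl-9-borabicyclo[3.3.1]nonane from 10 (boron on C1) | C1CCC2CCCC1B2CCCC(C)(C)/C=C(O[Si](C)(C)C(C)(C)C)/C=C/CO[Si](C)(C)C(C)(C)C | intermediate (not isolated)
14 | ethyl (2E,8Z,10E)-9,12-bis[(tert-butyldimethylsilyl)oxy]-3,7,7-trimethyldodeca-2,8,10-trienoate | CCOC(=O)/C=C(\C)CCCC(C)(C)/C=C(O[Si](C)(C)C(C)(C)C)/C=C/CO[Si](C)(C)C(C)(C)C | intermediate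
15 | (2E,8Z,10E)-9,12-bis[(tert-butyldimethylsilyl)oxy]-3,7,7-trimethyldodeca-2,8,10-trien-1-ol | OC/C=C(\C)CCCC(C)(C)/C=C(O[Si](C)(C)C(C)(C)C)/C=C/CO[Si](C)(C)C(C)(C)C | intermediate
16 | (2E,8Z,10E)-9,12-bis[(tert-butyldimethylsilyl)oxy]-3,7,7-trimethyldodeca-2,8,10-trienal | O=C/C=C(\C)CCCC(C)(C)/C=C(O[Si](C)(C)C(C)(C)C)/C=C/CO[Si](C)(C)C(C)(C)C | intermediate
17 | (1R,2R,4aR,8aR)-4-[(tert-butyldimethylsilyl)oxy]-2-{[(tert-butyldimethylsilyl)oxy]methyl}-5,5,8a-trimethyl-1,2,4a,5,6,7,8,8a-octahydronaphthalene-1-carbaldehyde | O=C[C@@H]1[C@H](CO[Si](C)(C)C(C)(C)C)C=C(O[Si](C)(C)C(C)(C)C)[C@@H]2C(C)(C)CCC[C@@]12C | intermediate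
18 | tert-butyl({(1R,2S,4aR,8aS)-4-[(tert-butyldimethylsilyl)oxy]-1-ethenyl-5,5,8a-trimethyl-1,2,4a,5,6,7,8,8a-octahydronaphthalen-2-yl}methoxy)dimethylsilane | C=C[C@@H]1[C@H](CO[Si](C)(C)C(C)(C)C)C=C(O[Si](C)(C)C(C)(C)C)[C@@H]2C(C)(C)CCC[C@@]12C | intermediate
19 | (4S,4aS,8aR)-3-{[(tert-butyldimethylsilyl)oxy]methyl}-4-ethenyl-4a,8,8-trimethyl-4a,5,6,7,8,8a-hexahydronaphthalen-1(4H)-one | C=C[C@@H]1C(CO[Si](C)(C)C(C)(C)C)=CC(=O)[C@@H]2C(C)(C)CCC[C@@]12C | intermediate
20 | N'-[(4S,4aS,8aR)-3-{[(tert-butyldimethylsilyl)oxy]methyl}-4-ethenyl-4a,8,8-trimethyl-4a,5,6,7,8,8a-hexahydronaphthalen-1(4H)-ylidene]-4-methylbenzenesulfonohydrazide | C=C[C@@H]1C(CO[Si](C)(C)C(C)(C)C)=CC(=NNS(=O)(=O)c3ccc(C)cc3)[C@@H]2C(C)(C)CCC[C@@]12C | intermediate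
21 | N'-[(1S,4S,4aS,8aR)-3-{[(tert-butyldimethylsilyl)oxy]methyl}-4-ethenyl-4a,8,8-trimethyl-1,4,4a,5,6,7,8,8a-octahydronaphthalen-1-yl]-4-methylbenzenesulfonohydrazide (boron-bound in the flask) | C=C[C@@H]1C(CO[Si](C)(C)C(C)(C)C)=C[C@H](NNS(=O)(=O)c3ccc(C)cc3)[C@@H]2C(C)(C)CCC[C@@]12C | intermediate (not isolated)
22 | [(1S,4S,4aS,8aR)-3-{[(tert-butyldimethylsilyl)oxy]methyl}-4-ethenyl-4a,8,8-trimethyl-1,4,4a,5,6,7,8,8a-octahydronaphthalen-1-yl]diazene | C=C[C@@H]1C(CO[Si](C)(C)C(C)(C)C)=C[C@H](N=N)[C@@H]2C(C)(C)CCC[C@@]12C | intermediate (not isolated)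
23 | tert-butyl{[(1R,2S,4aR,8aS)-1-ethenyl-5,5,8a-trimethyl-1,2,4a,5,6,7,8,8a-octahydronaphthalen-2-yl]methoxy}dimethylsilane | C=C[C@@H]1[C@@H](CO[Si](C)(C)C(C)(C)C)C=C[C@@H]2C(C)(C)CCC[C@@]12C | intermediate
24 | tert-butyl 4-chloro-3-oxobutanoate | CC(C)(C)OC(=O)CC(=O)CCl | starting material
25 | tert-butyl 4-acetoxy-3-oxobutanoate | CC(=O)OCC(=O)CC(=O)OC(C)(C)C | intermediate
26 | tert-butyl (2Z)-4-acetoxy-3-{[(trifluoromethyl)sulfonyl]oxy}but-2-enoate | CC(=O)OC/C(OS(=O)(=O)C(F)(F)F)=C/C(=O)OC(C)(C)C | intermediate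
27 | B-alkyl-9-borabicyclo[3.3.1]nonane from 23 (boron on C12) | C1CCC2CCCC1B2CC[C@@H]1[C@@H](CO[Si](C)(C)C(C)(C)C)C=C[C@@H]2C(C)(C)CCC[C@@]12C | intermediate (not isolated)
28 | tert-butyl (2E)-4-acetoxy-3-{2-[(1R,2S,4aR,8aS)-2-{[(tert-butyldimethylsilyl)oxy]methyl}-5,5,8a-trimethyl-1,2,4a,5,6,7,8,8a-octahydronaphthalen-1-yl]ethyl}but-2-enoate | CC(=O)OC/C(=C/C(=O)OC(C)(C)C)CC[C@@H]1[C@@H](CO[Si](C)(C)C(C)(C)C)C=C[C@@H]2C(C)(C)CCC[C@@]12C | intermediate
29 | (2E)-4-acetoxy-3-{2-[(1R,2S,4aR,8aS)-2-(hydroxymethyl)-5,5,8a-trimethyl-1,2,4a,5,6,7,8,8a-octahydronaphthalen-1-yl]ethyl}but-2-enoic acid | CC(=O)OC/C(=C/C(=O)O)CC[C@@H]1[C@@H](CO)C=C[C@@H]2C(C)(C)CCC[C@@]12C | intermediate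
30 | (2E)-4-acetoxy-3-{2-[(1R,2S,4aR,8aS)-2-formyl-5,5,8a-trimethyl-1,2,4a,5,6,7,8,8a-octahydronaphthalen-1-yl]ethyl}but-2-enoic acid (CNP0217581.1) | CC(=O)OC/C(=C/C(=O)O)CC[C@@H]1[C@@H](C=O)C=C[C@@H]2C(C)(C)CCC[C@@]12C | target

## Step count and uncertain steps

Total step count: 18. Longest linear sequence: 15 steps (steps 1–4, 6–13, 16–18); steps 5, 14 and 15 prepare the two enol triflates.

**Step 9 (key step, proposed new method).** What may go wrong: the β,β-disubstituted enal may be too unreactive toward closure of the congested C5–C10 bond. The acidic catalyst may cleave the silyl dienol ether, or the process may stop after a Mukaiyama–Michael addition. Endo/exo or facial selectivity may be poor because the C10 methyl and the tether compete for the shielded space of the catalyst. Fallback with known chemistry, from 16 back to 17: the trienal 16 is heated in toluene (BHT, 150 °C, sealed tube), a thermal type 1 intramolecular Diels–Alder reaction of a known kind. This should give 17 as a racemate with its enantiomer, ent-17 F1. The mixture is condensed with (1R,2R)-N,N'-dimethyl-1,2-diphenylethane-1,2-diamine to give two diastereomeric imidazolidines, the aminal of 17 F2 and the aminal of ent-17 F3, which are separated by chromatography. F2 is hydrolysed on wet silica or with aqueous NH4Cl/THF to return enantiopure 17. Absolute control thus moves from the catalyst to a classical resolution.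

**Step 12 (with step 13).** What may go wrong: slow or incomplete condensation at the C6 carbonyl, which is screened by the C4 and C10 methyl groups, and loss of the primary silyl ether on prolonged heating. Fallback, from 19 back to 23: dissolving-metal reduction of 19 (Li, NH3/THF, t-BuOH, −78 °C) protonates C8 axially, cis to the C10 methyl, and should give the saturated ketone (3S,4R,4aS,8aR)-3-{[(tert-butyldimethylsilyl)oxy]methyl}-4-ethenyl-4a,8,8-trimethyl-3,4,4a,5,6,7,8,8a-octahydronaphthalen-1(2H)-one F4. Kinetic enolisation toward the C7 methylene (KHMDS, PhNTf2, −78 °C) gives the enol triflate F5. Palladium-catalysed formate reduction (Pd(OAc)2, PPh3, HCO2H, n-Bu3N, DMF, 60 °C) gives 23.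

**Step 16.** What may go wrong: partial hydrolysis of the acetate under the aqueous basic coupling conditions, ionisation of the allylic acetate by Pd(0), and slow hydroboration of the vinyl group next to the quaternary C10. Fallback, from 23 back to 28: the alkylborane 27 is oxidised (NaBO3·4H2O) to the primary alcohol 2-[(1R,2S,4aR,8aS)-2-{[(tert-butyldimethylsilyl)oxy]methyl}-5,5,8a-trimethyl-1,2,4a,5,6,7,8,8a-octahydronaphthalen-1-yl]ethanol F6. This is converted (I2, PPh3, imidazole) into the iodide F7 and then (activated Zn, DMA) into the alkylzinc iodide F8. Base-free Negishi coupling of F8 with 26 (Pd2(dba)3, SPhos, THF/DMA, rt) gives 28.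

**Step 18.** What may go wrong: epimerisation at C8 or migration of the C6=C7 alkene into conjugation during oxidation or isolation of a polar acid-aldehyde, promoted by the free carboxylic acid and by acetic acid set free from the oxidant. Fallback, from 28 back to 30, changing the order of events: selective desilylation of 28 (HF·pyridine, THF/pyridine) gives the hydroxy ester tert-butyl (2E)-4-acetoxy-3-{2-[(1R,2S,4aR,8aS)-2-(hydroxymethyl)-5,5,8a-trimethyl-1,2,4a,5,6,7,8,8a-octahydronaphthalen-1-yl]ethyl}but-2-enoate F9. Dess–Martin oxidation gives the non-polar, easily purified aldehyde ester F10. The tert-butyl ester is then removed last by short exposure to TFA/CH2Cl2 at 0 °C, giving 30.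

## Further compounds

F1 | step 9 | ent-17, (1S,2S,4aS,8aS)-4-[(tert-butyldimethylsilyl)oxy]-2-{[(tert-butyldimethylsilyl)oxy]methyl}-5,5,8a-trimethyl-1,2,4a,5,6,7,8,8a-octahydronaphthalene-1-carbaldehyde | O=C[C@H]1[C@@H](CO[Si](C)(C)C(C)(C)C)C=C(O[Si](C)(C)C(C)(C)C)[C@H]2C(C)(C)CCC[C@]12C
F2 | step 9 | aminal of 17: (4R,5R)-1,3-dimethyl-4,5-diphenylimidazolidine carrying at C2 the decalin unit of 17 | CN1[C@H](c2ccccc2)[C@@H](c2ccccc2)N(C)C1[C@@H]1[C@H](CO[Si](C)(C)C(C)(C)C)C=C(O[Si](C)(C)C(C)(C)C)[C@@H]2C(C)(C)CCC[C@@]12C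
F3 | step 9 | aminal of ent-17: (4R,5R)-1,3-dimethyl-4,5-diphenylimidazolidine carrying at C2 the decalin unit of F1 | CN1[C@H](c2ccccc2)[C@@H](c2ccccc2)N(C)C1[C@H]1[C@@H](CO[Si](C)(C)C(C)(C)C)C=C(O[Si](C)(C)C(C)(C)C)[C@H]2C(C)(C)CCC[C@]12C
F4 | step 12 | (3S,4R,4aS,8aR)-3-{[(tert-butyldimethylsilyl)oxy]methyl}-4-ethenyl-4a,8,8-trimethyl-3,4,4a,5,6,7,8,8a-octahydronaphthalen-1(2H)-one | C=C[C@@H]1[C@@H](CO[Si](C)(C)C(C)(C)C)CC(=O)[C@@H]2C(C)(C)CCC[C@@]12C
F5 | step 12 | (3R,4R,4aS,8aR)-3-{[(tert-butyldimethylsilyl)oxy]methyl}-4-ethenyl-4a,8,8-trimethyl-3,4,4a,5,6,7,8,8a-octahydronaphthalen-1-yl trifluoromethanesulfonate | C=C[C@@H]1[C@@H](CO[Si](C)(C)C(C)(C)C)C=C(OS(=O)(=O)C(F)(F)F)[C@@H]2C(C)(C)CCC[C@@]12C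
F6 | step 16 | 2-[(1R,2S,4aR,8aS)-2-{[(tert-butyldimethylsilyl)oxy]methyl}-5,5,8a-trimethyl-1,2,4a,5,6,7,8,8a-octahydronaphthalen-1-yl]ethanol | OCC[C@@H]1[C@@H](CO[Si](C)(C)C(C)(C)C)C=C[C@@H]2C(C)(C)CCC[C@@]12C
F7 | step 16 | tert-butyl{[(1R,2S,4aR,8aS)-1-(2-iodoethyl)-5,5,8a-trimethyl-1,2,4a,5,6,7,8,8a-octahydronaphthalen-2-yl]methoxy}dimethylsilane | ICC[C@@H]1[C@@H](CO[Si](C)(C)C(C)(C)C)C=C[C@@H]2C(C)(C)CCC[C@@]12C
F8 | step 16 | alkylzinc iodide from F7 (zinc on C12) | I[Zn]CC[C@@H]1[C@@H](CO[Si](C)(C)C(C)(C)C)C=C[C@@H]2C(C)(C)CCC[C@@]12C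
F9 | step 18 | tert-butyl (2E)-4-acetoxy-3-{2-[(1R,2S,4aR,8aS)-2-(hydroxymethyl)-5,5,8a-trimethyl-1,2,4a,5,6,7,8,8a-octahydronaphthalen-1-yl]ethyl}but-2-enoate | CC(=O)OC/C(=C/C(=O)OC(C)(C)C)CC[C@@H]1[C@@H](CO)C=C[C@@H]2C(C)(C)CCC[C@@]12C
F10 | step 18 | tert-butyl (2E)-4-acetoxy-3-{2-[(1R,2S,4aR,8aS)-2-formyl-5,5,8a-trimethyl-1,2,4a,5,6,7,8,8a-octahydronaphthalen-1-yl]ethyl}but-2-enoate | CC(=O)OC/C(=C/C(=O)OC(C)(C)C)CC[C@@H]1[C@@H](C=O)C=C[C@@H]2C(C)(C)CCC[C@@]12C
A1 | alternative 1 | (3E,7E)-4,8,12-trimethyltrideca-3,7,11-trien-1-yl acetate (homofarnesyl acetate) | CC(=O)OCC/C=C(\C)CC/C=C(\C)CCC=C(C)C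
A2 | alternative 1 | 2-[(1R,4aR,8aR)-2,5,5,8a-tetramethyl-1,4,4a,5,6,7,8,8a-octahydronaphthalen-1-yl]ethyl acetate | CC(=O)OCC[C@@H]1C(C)=CC[C@@H]2C(C)(C)CCC[C@@]12C
A3 | alternative 2 | trans-fused 1-[(1E)-3-{[tert-butyl(dimethyl)silyl]oxy}prop-1-en-1-yl]-4a,8,8-trimethyloctahydro-1H-isochromen-3-one, alkenyl group trans to the 4a-methyl | O=C1C[C@]2(C)CCCC(C)(C)[C@H]2[C@H](/C=C/CO[Si](C)(C)C(C)(C)C)O1
A4 | alternative 2 | (1R,2R,4aR,8aR)-2-{[(tert-butyldimethylsilyl)oxy]methyl}-5,5,8a-trimethyl-1,2,4a,5,6,7,8,8a-octahydronaphthalene-1-carboxylic acid (8-epi series) | OC(=O)[C@@H]1[C@H](CO[Si](C)(C)C(C)(C)C)C=C[C@@H]2C(C)(C)CCC[C@@]12C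
A5 | alternative 3 | 3-(5-bromo-2-methylpentan-2-yl)-4-methylphenol | Cc1ccc(O)cc1C(C)(C)CCCBr
A6 | alternative 3 | (4aS)-4a,8,8-trimethyl-5,6,7,8-tetrahydronaphthalen-2(4aH)-one (would form as the racemate) | C[C@@]12CCCC(C)(C)C1=CC(=O)C=C2
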